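Sunday's run levels off at 1.4300 M, so 4.67% of its charge of starting material does not appear as product. Friday's flask repeats Saturday's charge, so its yield depends on how large that gap becomes there.

| flask | starting material | catalyst | product | time |
|---|---|---|---|---|
| Saturday's | 0.500 M | 0.00250 M |  |  |
| Sunday's | 1.50 M | 0.00250 M |  |  |
| Wednesday's | 0.500 M | 0.00250 M | 0.150 M |  |
| Tuesday's | 0.500 M | 0.00500 M |  |  |
| Friday's | 0.500 M | 0.00250 M |  | 230 min |

| run | time / min | [product] / M |
|---|---|---|
| Saturday's run | 3.3 | 0.0026 |
| Saturday's run | 9.9 | 0.0155 |
| Saturday's run | 19 | 0.0445 |
| Saturday's run | 30 | 0.0920 |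
| Saturday's run | 43 | 0.1686 |
| Saturday's run | 57 | 0.2563 |
| Saturday's run | 73 | 0.3528 |
| Saturday's run | 91 | 0.4151 |
| Sunday's run | 3.3 | 0.0025 |
| Sunday's run | 9.9 | 0.0347 |
| Sunday's run | 19 | 0.1451 |
| Sunday's run | 30 | 0.5073 |
| Sunday's run | 43 | 1.0929 |
| Sunday's run | 57 | 1.3723 |
| Sunday's run | 73 | 1.4267 |
| Sunday's run | 91 | 1.4300 |
| Wednesday's run | 3.3 | 0.1796 |
| Wednesday's run | 9.9 | 0.2466 |
| Wednesday's run | 19 | 0.3445 |
| Wednesday's run | 30 | 0.4501 |
| Wednesday's run | 43 | 0.5455 |
| Wednesday's run | 57 | 0.5988 |
| Wednesday's run | 73 | 0.6204 |
| Wednesday's run | 91 | 0.6310 |
| Tuesday's run | 3.3 | 0.0092 |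
| Tuesday's run | 9.9 | 0.0410 |
| Tuesday's run | 19 | 0.0915 |
| Tuesday's run | 30 | 0.1711 |
| Tuesday's run | 43 | 0.2787 |
| Tuesday's run | 57 | 0.3753 |
| Tuesday's run | 73 | 0.4361 |
| Tuesday's run | 91 | 0.4639 |

(standard deviation of a reading: 0.002 M)

1. the power of [catalyst] that the first rate follows, about the charge of the Saturday's run; measure it at two percent of starting material made into product
2. the power of [starting material] that the first rate follows, about the charge of the Saturday's run; measure it at two percent of starting material made into product (one fixed amount of product, the same in the runs compared)
3. product in the Friday's run at 230 min, as a share of the starting material charged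

- Overall: starting material -> product, with catalyst as catalyst.
- Constant volume, constant temperature.
- Readings of a species count what is bound in complexes too.
- An order is taken over about fifteen percent of the charge, up and down.

My own reckoning works with the fraction left. Suppose a side loss removes a fixed share of the remaining starting material each minute. The share lost is then that constant times the area under the fraction-left curve. These curves fall late and steeply, so the area is taken as the half-time, when product made reaches half of the charge.

How fast is the loss? Sunday's readings put its half-time at 35.4 min. The leak constant, the lost share divided by the half-time, is therefore 0.00132 min⁻¹.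

How much does Saturday's charge lose? Saturday's half-time reads 56.0 min, longer than Sunday's, so the lost share comes to 7.38%.

Is Friday's flask finished at 230 min? Saturday's unconverted fraction falls by 0.0306 min⁻¹ over its last two readings. Carried forward, this leaves 0.242% of the charge open, far less than the lost share. My estimate for Friday's flask is 92.6%.

The forecast gives 1 (0.6 to 1.6) for the catalyst order, 0.6 (0.2 to 1) for the starting-material order, and 95% (89% to 99%) for Friday's flask. Of the late flattening it says that it “suggests catalyst dying or approach to a limit”. My estimate lies below its value, inside its range.

The simulation gives 0.79, 0.31 and 92.6%.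

    catalyst + starting material ⇌ catalyst-substrate complex (23.16 M⁻¹ min⁻¹, 0.7500 min⁻¹)
    catalyst-substrate complex → product + catalyst (0.7440 min⁻¹)
    starting material + product → 2 product (0.09180 M⁻¹ min⁻¹)
    starting material → decomposed substrate (0.001404 min⁻¹)

In Saturday's run, the catalyst cycle through the catalyst-substrate complex ran from the start, and the rate stood at 0.0021 M min⁻¹ at two percent turned. Wednesday's run, charged with 0.150 M of product, had a faster rate at that amount made than Saturday's run, 0.0088 M min⁻¹. Autocatalysis ran while product was present. Decay to decomposed substrate ran while starting material remained. Friday's shortfall of 7.40% corresponds to 56.1 min at the leak constant. Wednesday's half-time of 24.4 min gives a lost share of 3.22%, and its last reading, at 91 min, leaves 3.80% of the charge unturned into product.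

The runs are simulated with made-up constants, noise included.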